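**Strategy**

The pyrrole ring is disconnected across N1–C2 and C3–S. C2 (with its bromine) and C3 (with its methylsulfanyl group) are read as the two carbons of a bromoalkyne sitting on C3a, next to the nitrogen-bearing C7a of the tribrominated benzene ring. A methylsulfenyl cation donor should add sulfur to C3 while the sulfonamide nitrogen adds to C2, so one anti addition closes the five-membered ring and sets both pyrrole substituents without touching the three aryl bromides. The precursor is 3,4,5-tribromo-N-tosylaniline carrying a bromoethynyl group at C2, built from 3,4,5-tribromoaniline by iodination, Sonogashira coupling, sulfonylation and bromodesilylation; detosylation finishes the synthesis.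

Key step: step 5

Remark: 3,4,5-tribromoaniline and dimethyl(methylsulfanyl)sulfonium tetrafluoroborate are assumed to be purchasable, and the thiirenium ion of step 5 is counted as a non-isolated intermediate.

**Route**

Step 1
Reactants: 1 3,4,5-tribromoaniline
Product: 2 3,4,5-tribromo-2-iodoaniline
Conditions: NIS (1.05 equiv), AcOH, rt, dark
Reagents that add atoms: N-iodosuccinimide, O=C1CCC(=O)N1I
Why: Electrophilic aromatic iodination ortho to the activating amino group should occur at C2, because the para position carries bromine and the two free ortho positions are equivalent, while one equivalent of NIS and the deactivating first iodine hold back a second iodination.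

Step 2
Reactants: 2 3,4,5-tribromo-2-iodoaniline; 3 trimethylsilylacetylene
Product: 4 3,4,5-tribromo-2-[(trimethylsilyl)ethynyl]aniline
Conditions: PdCl2(PPh3)2 (3 mol %), CuI (5 mol %), Et3N, THF, rt, Ar
Reagents that add atoms: none
Why: Sonogashira coupling, in which zerovalent palladium inserts into the C–I bond far faster than into the three C–Br bonds at room temperature, so only the iodide should be replaced by the silylalkyne and the free amine is tolerated.

Step 3
Reactants: 4 3,4,5-tribromo-2-[(trimethylsilyl)ethynyl]aniline; 5 4-methylbenzenesulfonyl chloride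
Product: 6 N-{3,4,5-tribromo-2-[(trimethylsilyl)ethynyl]phenyl}-4-methylbenzenesulfonamide
Conditions: pyridine, 0 °C → 50 °C
Reagents that add atoms: none
Why: N-Sulfonylation of the aniline with a sulfonyl chloride in pyridine (Hinsberg-type reaction) should stop at the monosulfonamide, because the product nitrogen is hindered by the ortho alkyne and far less nucleophilic.

Step 4
Reactants: 6 N-{3,4,5-tribromo-2-[(trimethylsilyl)ethynyl]phenyl}-4-methylbenzenesulfonamide
Product: 7 N-[3,4,5-tribromo-2-(bromoethynyl)phenyl]-4-methylbenzenesulfonamide
Conditions: NBS (1.2 equiv), AgNO3 (10 mol %), acetone, rt, dark; aq. Na2S2O3 work-up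
Reagents that add atoms: N-bromosuccinimide, O=C1CCC(=O)N1Br
Why: AgNO3-catalysed bromodesilylation of an alkynylsilane with NBS exchanges the C(sp)–Si bond for C(sp)–Br at room temperature, and the sulfonylated, halogen-crowded arene offers no competing site for ring bromination.

Step 5
Reactants: 7 N-[3,4,5-tribromo-2-(bromoethynyl)phenyl]-4-methylbenzenesulfonamide; 8 dimethyl(methylsulfanyl)sulfonium tetrafluoroborate
Product: 10 2,4,5,6-tetrabromo-3-(methylsulfanyl)-1-(4-methylbenzenesulfonyl)-1H-indole, via S-methylthiirenium tetrafluoroborate 9 (not isolated)
Conditions: 8 (1.5 equiv), CH2Cl2, 0 °C → rt, Ar; aq. NaHCO3 work-up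
Reagents that add atoms: none
Why: Reagent 8 transfers MeS+ to the alkyne of 7 to give thiirenium ion 9, the sulfonamide nitrogen opens it from the side opposite sulfur at the bromine-bearing carbon, and loss of the N–H proton gives the aromatic N-sulfonylindole 10. The closest known reaction type is the electrophilic cyclisation of 2-alkynylaniline derivatives with sulfenyl, selenyl or iodine electrophiles, together with the methylthio-cyclisation of ortho-heteroatom-substituted arylalkynes by the same sulfonium salt; here that chemistry is applied to an alkyne that ends in bromine. The pyrrole ring closes in a 5-endo-dig mode, forming N1–C2 and C3–S in one operation. No stereocentre is created. The step needs nitrogen to attack the distal alkyne carbon faster than any external nucleophile does: attack at the proximal carbon would be a 4-exo closure and is geometrically excluded, the bromine lone pairs stabilise positive charge on the carbon they sit on, and tetrafluoroborate in dichloromethane offers no competing nucleophile. The sulfonyl group keeps the N–H acidic enough to be lost after closure and shields nitrogen from irreversible sulfenylation.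

Step 6
Reactants: 10 2,4,5,6-tetrabromo-3-(methylsulfanyl)-1-(4-methylbenzenesulfonyl)-1H-indole
Product: 11 2,4,5,6-tetrabromo-3-(methylsulfanyl)-1H-indole
Conditions: Cs2CO3 (3 equiv), THF/MeOH, rt; aq. NH4Cl
Reagents that add atoms: none
Why: Base-mediated methanolysis of an N-sulfonylindole (methoxide attack at sulfur) should be fast at room temperature because the tetrabrominated indolide is an excellent leaving group, and neither the C–Br bonds nor the thioether react with carbonate in methanol.

**Compound list**

1 | 3,4,5-tribromoaniline | Nc1cc(Br)c(Br)c(Br)c1 | starting material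
2 | 3,4,5-tribromo-2-iodoaniline | Nc1cc(Br)c(Br)c(Br)c1I | intermediate
3 | trimethylsilylacetylene | C#C[Si](C)(C)C | starting material
4 | 3,4,5-tribromo-2-[(trimethylsilyl)ethynyl]aniline | C[Si](C)(C)C#Cc1c(N)cc(Br)c(Br)c1Br | intermediate
5 | 4-methylbenzenesulfonyl chloride | Cc1ccc(cc1)S(Cl)(=O)=O | starting material
6 | N-{3,4,5-tribromo-2-[(trimethylsilyl)ethynyl]phenyl}-4-methylbenzenesulfonamide | Cc1ccc(cc1)S(=O)(=O)Nc1cc(Br)c(Br)c(Br)c1C#C[Si](C)(C)C | intermediate
7 | N-[3,4,5-tribromo-2-(bromoethynyl)phenyl]-4-methylbenzenesulfonamide | Cc1ccc(cc1)S(=O)(=O)Nc1cc(Br)c(Br)c(Br)c1C#CBr | intermediate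
8 | dimethyl(methylsulfanyl)sulfonium tetrafluoroborate | CS[S+](C)C.F[B-](F)(F)F | starting material
9 | 2-bromo-1-methyl-3-{4,5,6-tribromo-2-[(4-methylbenzenesulfonyl)amino]phenyl}thiiren-1-ium tetrafluoroborate | C[S+]1C(Br)=C1c2c(NS(=O)(=O)c3ccc(C)cc3)cc(Br)c(Br)c2Br.F[B-](F)(F)F | intermediate
10 | 2,4,5,6-tetrabromo-3-(methylsulfanyl)-1-(4-methylbenzenesulfonyl)-1H-indole | CSc1c(Br)n(S(=O)(=O)c2ccc(C)cc2)c2cc(Br)c(Br)c(Br)c12 | intermediate
11 | 2,4,5,6-tetrabromo-3-(methylsulfanyl)-1H-indole | CSc1c(Br)[nH]c2cc(Br)c(Br)c(Br)c12 | target

**Step count and risks**

Total step count: 6. Longest linear sequence: 6 steps (1 → 2 → 4 → 6 → 7 → 10 → 11).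

The three steps most likely to fail:

Step 5. The bromoalkyne is electron-poor, so sulfenium transfer may be slow. The thiirenium ion may also be diverted before the ring closes, by capture with dimethyl sulfide or water or by sulfenylation at nitrogen. The fallback builds the indole first and introduces sulfur and the C2 bromine afterwards by electrophilic substitution. It sets out from 4. Protodesilylation (K2CO3, MeOH, rt) should give 3,4,5-tribromo-2-ethynylaniline F1. CuI-catalysed 5-endo-dig hydroamination (CuI, DMF, 100 °C, Castro-type indole synthesis) should give 4,5,6-tribromo-1H-indole F2. MgBr2-catalysed C3 sulfenylation with N-(methylsulfanyl)phthalimide (CSN1C(=O)c2ccccc2C1=O; DMAc, 90 °C) should give 4,5,6-tribromo-3-(methylsulfanyl)-1H-indole F3. NBS (1.0 equiv, CH2Cl2, 0 °C) should then brominate the only free pyrrole position, C2, and the fallback comes back to the route at 11.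

Step 4. AgNO3 may trigger premature hydroamination of the alkyne by the neighbouring sulfonamide, or bromine may be delivered to nitrogen instead of replacing silicon at carbon. The fallback separates the two events and omits silver. It sets out from 6. K2CO3 in MeOH at rt should remove the silyl group to give N-(3,4,5-tribromo-2-ethynylphenyl)-4-methylbenzenesulfonamide F4. Deprotonative bromination of the terminal alkyne with NBS and DBU (2.2 equiv) in MeCN at 0 °C, followed by Na2S2O3 work-up to return any N-bromo sulfonamide to N–H, should rejoin the route at 7.

Step 3. The nitrogen of 4 is weakly nucleophilic (three bromines and an ortho alkyne), so sulfonylation may stall, and forcing it risks double sulfonylation or loss of the silyl group. The fallback inverts the order of sulfonylation and alkynylation. It sets out from 2. Sulfonylation with 5 in pyridine at 80 °C, which the robust iodoarene tolerates, should give N-(3,4,5-tribromo-2-iodophenyl)-4-methylbenzenesulfonamide F5. Sonogashira coupling of this iodide with 3 under the conditions of step 2 should rejoin the route at 6.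

**Further compounds**

F1 | step 5 | 3,4,5-tribromo-2-ethynylaniline | C#Cc1c(N)cc(Br)c(Br)c1Br
F2 | step 5 | 4,5,6-tribromo-1H-indole | Brc1cc2[nH]ccc2c(Br)c1Br
F3 | step 5 | 4,5,6-tribromo-3-(methylsulfanyl)-1H-indole | CSc1c[nH]c2cc(Br)c(Br)c(Br)c12
F4 | step 4 | N-(3,4,5-tribromo-2-ethynylphenyl)-4-methylbenzenesulfonamide | Cc1ccc(cc1)S(=O)(=O)Nc1cc(Br)c(Br)c(Br)c1C#C
F5 | step 3 | N-(3,4,5-tribromo-2-iodophenyl)-4-methylbenzenesulfonamide | Cc1ccc(cc1)S(=O)(=O)Nc1cc(Br)c(Br)c(Br)c1I
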